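**Assessment of the direct plan**

A direct plan would make the (4R)-β-benzyl lactone A2 by amine-catalysed addition of an aldehyde enamine to the CH2-terminated syringyl quinone methide A1 released in situ, then reduction and lactonisation. It would then C-benzylate the enolate of A2 with the protected guaiacyl bromide A3 to the trans lactone A4 and hydrogenolyse.
Its weakest steps would be:
(a) the catalytic addition to A1: it would set C4, the one centre that cannot be corrected later, by a reaction type not shown for an unsubstituted quinone methide, so this stereocentre would be left to chance;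
(b) the benzylation of A2 as a phenoxide–enolate dianion: O-alkylation, double alkylation and proton exchange would all be paid for in the most valuable intermediate;
(c) the masking of the quinone methide precursor and the benzyl on/off at a single phenol: operations that would build no skeletal bond.

**Plan of the new route**

The retrosynthesis opens the lactone at the acyl–O bond (O1–C2), reads C5 as the stump of a propenyl group, and cuts the C3–C4 bond by a retro-[3,3] shift to an ester of a 3-arylpropanoic acid with an (R,E)-allylic alcohol. That alcohol is cut at ArCH2–C(sp) into a benzylic bromide and (R)-but-3-yn-2-ol.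
Enabling feature: in the ring O1–C2–C3–C4–C5, C3 is α to the C2 carbonyl and C4 carries the one-carbon, O-bearing C5. This is the γ,δ-unsaturated acid pattern of an ester-enolate Claisen product.
The only ring is closed last, after both benzyl arms and both stereocentres exist.
C4 (not epimerisable) is set by 1,3-chirality transfer from a purchased carbinol centre and an E olefin made by hydride reduction. C3 (α to C=O) is set by ketene acetal geometry and then funnelled to trans by base.
Hence there is no quinone methide, no catalyst-controlled stereocentre and no enolate benzylation on late material. One kind of protecting group falls in a single final operation.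

Key step: step 7

Remark: the target is read as the (3R,4R)-trans lactone; both phenols are carried as benzyl ethers from the start.

**Route**

Step 1
Reactants: 1 4-(hydroxymethyl)-2,6-dimethoxyphenol (syringyl alcohol)
Product: 2 [4-(benzyloxy)-3,5-dimethoxyphenyl]methanol
Conditions: BnBr (1.1 equiv), K2CO3 (1.5 equiv), acetone, 55 °C
Reagents that add atoms: benzyl bromide, BrCc1ccccc1
Why: Williamson etherification: K2CO3 ionises only the phenol, so the phenoxide is benzylated while the benzylic alcohol stays untouched.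

Step 2
Reactants: 2 [4-(benzyloxy)-3,5-dimethoxyphenyl]methanol
Product: 3 2-(benzyloxy)-5-(bromomethyl)-1,3-dimethoxybenzene
Conditions: PBr3 (0.4 equiv), CH2Cl2, 0 °C; used crude
Reagents that add atoms: phosphorus tribromide, BrP(Br)Br
Why: PBr3 bromination of a primary benzylic alcohol (SN2 on the phosphite ester) leaves the aryl ethers untouched.

Step 3
Reactants: 3 2-(benzyloxy)-5-(bromomethyl)-1,3-dimethoxybenzene; 4 (R)-but-3-yn-2-ol
Product: 6 (2R)-5-[4-(benzyloxy)-3,5-dimethoxyphenyl]pent-3-yn-2-ol, via bis(bromomagnesium) salt 5 (not isolated)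
Conditions: 4, EtMgBr (2.1 equiv), THF, 0 → 40 °C; CuCl (10 mol%); then 3, 50 °C; aq. NH4Cl
Reagents that add atoms: none
Why: Copper-catalysed coupling of an alkynyl Grignard reagent with a benzylic bromide: the alkoxide–acetylide 5 is transmetalated to a copper acetylide that displaces bromide at the benzylic carbon, and the carbinol centre is not involved and stays R.

Step 4
Reactants: 6 (2R)-5-[4-(benzyloxy)-3,5-dimethoxyphenyl]pent-3-yn-2-ol
Product: 7 (2R,3E)-5-[4-(benzyloxy)-3,5-dimethoxyphenyl]pent-3-en-2-ol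
Conditions: NaAlH2(OCH2CH2OMe)2 (2.5 equiv), THF, 0 °C → rt; aq. potassium sodium tartrate
Reagents that add atoms: none
Why: Alkoxide-directed trans-hydroalumination of a propargylic alcohol followed by protonolysis of the vinylalane should give the E-allylic alcohol only, with the carbinol stereocentre untouched.

Step 5
Reactants: 8 3-(4-hydroxy-3-methoxyphenyl)propanoic acid (dihydroferulic acid)
Product: 10 3-[4-(benzyloxy)-3-methoxyphenyl]propanoic acid, via benzyl ester 9 (not isolated)
Conditions: BnBr (2.3 equiv), K2CO3 (3 equiv), DMF, 60 °C; then 2 M NaOH, MeOH, 60 °C; HCl to pH 2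
Reagents that add atoms: benzyl bromide, BrCc1ccccc1; sodium hydroxide, [Na+].[OH-]
Why: Williamson alkylation of phenoxide and carboxylate, then saponification of the benzyl ester in the same pot, leaves only the robust aryl benzyl ether.

Step 6
Reactants: 7 (2R,3E)-5-[4-(benzyloxy)-3,5-dimethoxyphenyl]pent-3-en-2-ol; 10 3-[4-(benzyloxy)-3-methoxyphenyl]propanoic acid
Product: 11 (2R,3E)-5-[4-(benzyloxy)-3,5-dimethoxyphenyl]pent-3-en-2-yl 3-[4-(benzyloxy)-3-methoxyphenyl]propanoate
Conditions: DCC (1.2 equiv), DMAP (0.1 equiv), CH2Cl2, 0 °C → rt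
Reagents that add atoms: none
Why: Steglich esterification activates the acid (O-acylisourea, then N-acylpyridinium), so the C–O bond of the alcohol is never broken and the R configuration and E geometry are retained.

Step 7
Reactants: 11 (2R,3E)-5-[4-(benzyloxy)-3,5-dimethoxyphenyl]pent-3-en-2-yl 3-[4-(benzyloxy)-3-methoxyphenyl]propanoate
Product: 15 (2R,3S,4E)-2-[4-(benzyloxy)-3-methoxybenzyl]-3-[4-(benzyloxy)-3,5-dimethoxybenzyl]hex-4-enoic acid, via lithium enolate 12 (not isolated), via silyl ketene acetal 13 (not isolated), via silyl ester 14 (not isolated)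
Conditions: LiN(iPr)2 (1.3 equiv), THF/DMPU (55:45), −78 °C; TBSCl (1.5 equiv), −78 °C → rt, then 50 °C; 1 M HCl/THF
Reagents that add atoms: none
Why: LiN(iPr)2 in THF/DMPU deprotonates the ester through an open transition state to enolate 12 with ArCH2 cis to O–Li, TBSCl traps it as the (Z)-ketene acetal 13, and on warming 13 undergoes a concerted suprafacial [3,3]-sigmatropic shift through a chair to silyl ester 14, which aqueous acid hydrolyses to 15. The reaction type is the Ireland–Claisen rearrangement of esters of enantioenriched secondary (E)-allylic alcohols, for which 1,3-chirality transfer is well established. No ring is closed: the six-membered array exists only in the transition state, and the lactone is closed in step 8. C3 of 15 (later C4 of the lactone) is controlled by the (R)-carbinol centre and the E olefin, because the C-methyl group sits pseudo-equatorial (an axial methyl would clash with OTBS in a 1,3-diaxial way) and C–O cleavage and C–C formation occur on the same face of the allyl unit, which should give 3S and an E propenyl group. C2 of 15 (later C3) is controlled by the ketene acetal geometry within the same chair (both benzyl arms pseudo-equatorial), which should give 2R, the 2,3-syn acid that maps onto the trans lactone. The step needs faithful chirality transfer to C3, secured by the geometric and enantiomeric purity of 11 inherited from steps 3 and 4, whereas any leakage in ketene acetal geometry or a boat component touches only C2, which is α to the carboxyl group and is corrected by equilibration in step 8.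

Step 8
Reactants: 15 (2R,3S,4E)-2-[4-(benzyloxy)-3-methoxybenzyl]-3-[4-(benzyloxy)-3,5-dimethoxybenzyl]hex-4-enoic acid
Product: 19 (3R,4R)-3-[4-(benzyloxy)-3-methoxybenzyl]-4-[4-(benzyloxy)-3,5-dimethoxybenzyl]dihydrofuran-2(3H)-one, via ozonide 16 (not isolated), via aldehyde acid 17 (not isolated), via hydroxy acid 18 (not isolated)
Conditions: O3, CH2Cl2, −78 °C (Sudan Red 7B end point); NaBH4 (5 equiv), MeOH, −78 → 0 °C; 2 M HCl, rt; then DBU (0.3 equiv), toluene, 80 °C
Reagents that add atoms: ozone, [O-][O+]=O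
Why: Ozonolysis of the only C=C bond gives ozonide 16, NaBH4 reduces it through aldehyde 17 straight to γ-hydroxy acid 18 before the α-centre can enolise, acid closes the γ-lactone (5-exo-trig acyl substitution), and DBU equilibrates C3 through the lactone enolate to the thermodynamically favoured trans isomer, so any C2 epimer from step 7 converges on 19 while the non-acidic C4 is unaffected.

Step 9
Reactants: 19 (3R,4R)-3-[4-(benzyloxy)-3-methoxybenzyl]-4-[4-(benzyloxy)-3,5-dimethoxybenzyl]dihydrofuran-2(3H)-one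
Product: 20 (3R,4R)-3-(4-hydroxy-3-methoxybenzyl)-4-(4-hydroxy-3,5-dimethoxybenzyl)dihydrofuran-2(3H)-one (target)
Conditions: H2 (1 atm), 10% Pd/C, EtOAc/EtOH, rt
Reagents that add atoms: none
Why: Catalytic hydrogenolysis of both aryl benzyl ethers under neutral conditions frees the two phenols and leaves the lactone, the benzylic C–C bonds and both stereocentres untouched.

**Compound list**

1 | 4-(hydroxymethyl)-2,6-dimethoxyphenol (syringyl alcohol) | COc1cc(CO)cc(OC)c1O | starting material
2 | [4-(benzyloxy)-3,5-dimethoxyphenyl]methanol | OCc1cc(OC)c(OCc2ccccc2)c(OC)c1 | intermediate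
3 | 2-(benzyloxy)-5-(bromomethyl)-1,3-dimethoxybenzene | BrCc1cc(OC)c(OCc2ccccc2)c(OC)c1 | intermediate
4 | (R)-but-3-yn-2-ol | C[C@@H](O)C#C | starting material
5 | bromomagnesium (2R)-4-(bromomagnesio)but-3-yn-2-olate | C[C@@H](O[Mg]Br)C#C[Mg]Br | intermediate (not isolated)
6 | (2R)-5-[4-(benzyloxy)-3,5-dimethoxyphenyl]pent-3-yn-2-ol | C[C@@H](O)C#CCc1cc(OC)c(OCc2ccccc2)c(OC)c1 | intermediate
7 | (2R,3E)-5-[4-(benzyloxy)-3,5-dimethoxyphenyl]pent-3-en-2-ol | C[C@@H](O)/C=C/Cc1cc(OC)c(OCc2ccccc2)c(OC)c1 | intermediate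
8 | 3-(4-hydroxy-3-methoxyphenyl)propanoic acid (dihydroferulic acid) | COc1cc(CCC(=O)O)ccc1O | starting material
9 | benzyl 3-[4-(benzyloxy)-3-methoxyphenyl]propanoate | COc1cc(CCC(=O)OCc2ccccc2)ccc1OCc1ccccc1 | intermediate (not isolated)
10 | 3-[4-(benzyloxy)-3-methoxyphenyl]propanoic acid | COc1cc(CCC(=O)O)ccc1OCc1ccccc1 | intermediate
11 | (2R,3E)-5-[4-(benzyloxy)-3,5-dimethoxyphenyl]pent-3-en-2-yl 3-[4-(benzyloxy)-3-methoxyphenyl]propanoate | C[C@@H](OC(=O)CCc1ccc(OCc2ccccc2)c(OC)c1)/C=C/Cc1cc(OC)c(OCc2ccccc2)c(OC)c1 | intermediate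
12 | lithium enolate of 11, ArCH2 cis to O–Li, carbinol R, allyl olefin E | [Li+].C[C@@H](OC(/[O-])=C/Cc1ccc(OCc2ccccc2)c(OC)c1)/C=C/Cc1cc(OC)c(OCc2ccccc2)c(OC)c1 | intermediate (not isolated)
13 | tert-butyldimethylsilyl ketene acetal of 11, Z at the ketene acetal C=C (ArCH2 cis to OSi), carbinol R, allyl olefin E | C[C@@H](OC(/O[Si](C)(C)C(C)(C)C)=C/Cc1ccc(OCc2ccccc2)c(OC)c1)/C=C/Cc1cc(OC)c(OCc2ccccc2)c(OC)c1 | intermediate (not isolated)
14 | tert-butyldimethylsilyl (2R,3S,4E)-2-[4-(benzyloxy)-3-methoxybenzyl]-3-[4-(benzyloxy)-3,5-dimethoxybenzyl]hex-4-enoate | CC(C)(C)[Si](C)(C)OC(=O)[C@H](Cc1ccc(OCc2ccccc2)c(OC)c1)[C@H](/C=C/C)Cc1cc(OC)c(OCc2ccccc2)c(OC)c1 | intermediate (not isolated)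
15 | (2R,3S,4E)-2-[4-(benzyloxy)-3-methoxybenzyl]-3-[4-(benzyloxy)-3,5-dimethoxybenzyl]hex-4-enoic acid | OC(=O)[C@H](Cc1ccc(OCc2ccccc2)c(OC)c1)[C@H](/C=C/C)Cc1cc(OC)c(OCc2ccccc2)c(OC)c1 | intermediate
16 | (2R,3R)-2-[4-(benzyloxy)-3-methoxybenzyl]-4-[4-(benzyloxy)-3,5-dimethoxyphenyl]-3-(5-methyl-1,2,4-trioxolan-3-yl)butanoic acid (mixture at the trioxolane carbons) | OC(=O)[C@H](Cc1ccc(OCc2ccccc2)c(OC)c1)[C@H](C1OOC(C)O1)Cc1cc(OC)c(OCc2ccccc2)c(OC)c1 | intermediate (not isolated)
17 | (2R,3R)-2-[4-(benzyloxy)-3-methoxybenzyl]-3-[4-(benzyloxy)-3,5-dimethoxybenzyl]-4-oxobutanoic acid | OC(=O)[C@H](Cc1ccc(OCc2ccccc2)c(OC)c1)[C@H](C=O)Cc1cc(OC)c(OCc2ccccc2)c(OC)c1 | intermediate (not isolated)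
18 | (2R,3R)-2-[4-(benzyloxy)-3-methoxybenzyl]-3-[4-(benzyloxy)-3,5-dimethoxybenzyl]-4-hydroxybutanoic acid | OC(=O)[C@H](Cc1ccc(OCc2ccccc2)c(OC)c1)[C@H](CO)Cc1cc(OC)c(OCc2ccccc2)c(OC)c1 | intermediate (not isolated)
19 | (3R,4R)-3-[4-(benzyloxy)-3-methoxybenzyl]-4-[4-(benzyloxy)-3,5-dimethoxybenzyl]dihydrofuran-2(3H)-one (trans) | COc1cc(C[C@H]2C(=O)OC[C@@H]2Cc2cc(OC)c(OCc3ccccc3)c(OC)c2)ccc1OCc1ccccc1 | intermediate
20 | (3R,4R)-3-(4-hydroxy-3-methoxybenzyl)-4-(4-hydroxy-3,5-dimethoxybenzyl)dihydrofuran-2(3H)-one (trans) | COc1cc(C[C@H]2C(=O)OC[C@@H]2Cc2cc(OC)c(O)c(OC)c2)ccc1O | target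

**Step count and risks**

Total step count: 9. Longest linear sequence: 8 steps (steps 1, 2, 3, 4, 6, 7, 8, 9).

Steps most likely to fail:

Step 7. The ketene acetal geometry may erode, a boat pathway may compete, or the ester enolate may fragment to a ketene and the allylic alkoxide before it is silylated. The fallback sets out from allylic alcohol 7 and transfers its chirality under neutral thermal conditions by a Johnson–Claisen rearrangement with triethyl orthoacetate (cat. propanoic acid, 140 °C). This should give ethyl (3R,4E)-3-[4-(benzyloxy)-3,5-dimethoxybenzyl]hex-4-enoate F1, with the C4-to-be centre set as in the main route. The lithium enolate of F1 (LiN(iPr)2, THF, −78 °C) would then be benzylated with 1-(benzyloxy)-4-(bromomethyl)-2-methoxybenzene F2, made from commercial [4-(benzyloxy)-3-methoxyphenyl]methanol and PBr3. That would give ethyl (2RS,3S,4E)-2-[4-(benzyloxy)-3-methoxybenzyl]-3-[4-(benzyloxy)-3,5-dimethoxybenzyl]hex-4-enoate F3 as a mixture at C2. Ozonolysis and NaBH4 reduction as in step 8 would give ethyl (2RS,3R)-2-[4-(benzyloxy)-3-methoxybenzyl]-3-[4-(benzyloxy)-3,5-dimethoxybenzyl]-4-hydroxybutanoate F4. Acid and then DBU would close the lactone and equilibrate C3 to trans, so the route is rejoined at 19.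

Step 8. Ozone may over-oxidise the two electron-rich aryl ether rings, or the α-centre of the transient aldehyde may epimerise. The fallback sets out from acid 15 and cleaves the olefin without ozone by a Lemieux–Johnson oxidation (OsO4 cat., NaIO4, 2,6-lutidine, dioxane/H2O). The carboxylate form should keep the intermediate (2R,3R)-2-[4-(benzyloxy)-3-methoxybenzyl]-3-[4-(benzyloxy)-3,5-dimethoxybenzyl]-4,5-dihydroxyhexanoic acid F5 from lactonising before periodate cleaves it. The route is rejoined at aldehyde acid 17, which is reduced at once with NaBH4 and carried on as in step 8.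

Step 3. The benzylic bromide may homocouple, or the skipped aryl alkyne may isomerise to an allene under the basic conditions. The fallback sets out from alkyne 4. Hydroboration with pinacolborane (2.2 equiv, Cp2Zr(H)Cl cat., Et3N) would give (2R,3E)-4-(4,4,5,5-tetramethyl-1,3,2-dioxaborolan-2-yl)but-3-en-2-ol F6. An sp2–sp3 Suzuki–Miyaura coupling of F6 with bromide 3 (Pd(PPh3)4, zerovalent palladium, K2CO3, THF/H2O, 60 °C) would then give the E-allylic alcohol directly. The route is rejoined at 7, with the E geometry coming from the syn hydroboration and without the alkyne coupling or the hydride reduction.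

**Further compounds**

F1 | step 7 | ethyl (3R,4E)-3-[4-(benzyloxy)-3,5-dimethoxybenzyl]hex-4-enoate | CCOC(=O)C[C@H](/C=C/C)Cc1cc(OC)c(OCc2ccccc2)c(OC)c1
F2 | step 7 | 1-(benzyloxy)-4-(bromomethyl)-2-methoxybenzene | COc1cc(CBr)ccc1OCc1ccccc1
F3 | step 7 | ethyl (2RS,3S,4E)-2-[4-(benzyloxy)-3-methoxybenzyl]-3-[4-(benzyloxy)-3,5-dimethoxybenzyl]hex-4-enoate | CCOC(=O)C(Cc1ccc(OCc2ccccc2)c(OC)c1)[C@H](/C=C/C)Cc1cc(OC)c(OCc2ccccc2)c(OC)c1
F4 | step 7 | ethyl (2RS,3R)-2-[4-(benzyloxy)-3-methoxybenzyl]-3-[4-(benzyloxy)-3,5-dimethoxybenzyl]-4-hydroxybutanoate | CCOC(=O)C(Cc1ccc(OCc2ccccc2)c(OC)c1)[C@H](CO)Cc1cc(OC)c(OCc2ccccc2)c(OC)c1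
F5 | step 8 | (2R,3R)-2-[4-(benzyloxy)-3-methoxybenzyl]-3-[4-(benzyloxy)-3,5-dimethoxybenzyl]-4,5-dihydroxyhexanoic acid (syn diol, mixture at C4 and C5) | OC(=O)[C@H](Cc1ccc(OCc2ccccc2)c(OC)c1)[C@H](C(O)C(C)O)Cc1cc(OC)c(OCc2ccccc2)c(OC)c1
F6 | step 3 | (2R,3E)-4-(4,4,5,5-tetramethyl-1,3,2-dioxaborolan-2-yl)but-3-en-2-ol | C[C@@H](O)/C=C/B1OC(C)(C)C(C)(C)O1
A1 | direct plan | 2,6-dimethoxy-4-methylidenecyclohexa-2,5-dien-1-one (syringyl p-quinone methide) | C=C1C=C(OC)C(=O)C(OC)=C1
A2 | direct plan | (4R)-4-(4-hydroxy-3,5-dimethoxybenzyl)dihydrofuran-2(3H)-one | O=C1OC[C@@H](C1)Cc1cc(OC)c(O)c(OC)c1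
A3 | direct plan | 1-(benzyloxy)-4-(bromomethyl)-2-methoxybenzene | COc1cc(CBr)ccc1OCc1ccccc1
A4 | direct plan | (3R,4R)-3-[4-(benzyloxy)-3-methoxybenzyl]-4-(4-hydroxy-3,5-dimethoxybenzyl)dihydrofuran-2(3H)-one | COc1cc(C[C@H]2C(=O)OC[C@@H]2Cc2cc(OC)c(O)c(OC)c2)ccc1OCc1ccccc1
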